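How much target stands beside the other capture product in the flask, early, midway and at the end?

- ratio of target to other capture product at 50 min
- ratio of target to other capture product at 5.0 h
- ratio of target to other capture product at 25 h

| flask | substrate | second nucleophile | solid first nucleophile | remark | time |
|---|---|---|---|---|---|
| Thursday's | 0.075 M | 0.95 equiv | 5 equiv | run made earlier |  |
| Wednesday's | 0.30 M | 0.95 equiv | 5 equiv | run made earlier |  |
| Friday's | 0.15 M | 0.47 equiv | 5 equiv | run made earlier |  |
| flask | 0.15 M | 0.950 equiv | 5.00 equiv |  | 25 h |

- Thursday's (time / h: target / %, other capture product / %): 2.00: 0.5, 1.3; 4.00: 2.2, 2.5; 8.00: 2.7, 5.4; 12.0: 2.6, 2.3; 25.0: 0.3, 3.6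
- Wednesday's (time / h: target / %, other capture product / %): 5.00: 0.7, 10.4; 10.0: 1.6, 16.1; 15.0: 2.4, 15.9; 20.0: 1.4, 17.6; 25.0: 1.8, 15.1
- Friday's (time / h: target / %, other capture product / %): 2.00: 0, 1.8; 4.00: 1.8, 2.5; 8.00: 1.6, 4.7; 12.0: 3.3, 2.1; 25.0: 3.8, 4.5

(standard deviation of a reading: 1 percentage point)

- at the start none of the solid first nucleophile is in solution
- a reading or a percentage of target counts all its forms, free or not

I follow one substrate molecule and ask its chance of ending as other capture product. Wednesday's readings from 10.0 h on average 16.2%, which are odds of 0.193. I scale these by the charged concentration of second nucleophile and get 0.0965 for the flask: the capture odds, the chance of ending as other capture product over the chance of ending as anything else. They mean a share of 8.80%.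

Thursday and Friday test this. They charge 0.0712 M and 0.0705 M of second nucleophile, the odds give 4.60%, and their readings from 8.00 h on average 3.77% and 3.77%.

But one number is not enough for the ratio. Target reads 0.3%, 1.8% and 3.8% at 25.0 h, a mean of 1.97%, so my end ratio is 0.224. Early target lags: Wednesday reads 0.7% beside 10.4% at 5.00 h, and for such times I commit to no figure.

The forecast says 0.12, 0.33 and 0.2, the last lower than mine; it too takes Friday's reading at half the nucleophile to mean scaling with concentration times equivalents, and for the other capture product it expects “a plateau near 8%”.

The flask gives 0.0773, 0.216 and 0.260.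

    substrate → intermediate (k = 0.220 h⁻¹)
    first nucleophile + intermediate → target (k = 99.0 M⁻¹ h⁻¹)
    second nucleophile + intermediate → other capture product (k = 190 M⁻¹ h⁻¹)
    intermediate → solvolysis product (k = 240 h⁻¹)
    solid first nucleophile ⇌ first nucleophile, rate k5*(cs5 - [first nucleophile]) while solid is left; crystals form when [first nucleophile] > cs5 (solubility = 0.0900 M, k = 0.690 h⁻¹)
    first nucleophile + target ⇌ idle adduct, settled at all times (K = 11.0 M⁻¹)

At 3.14 h the flask's intermediate goes to solvolysis product 9.3 times as fast as to other capture product, a selectivity factor. At 25.0 h the flask holds 87.7% solvolysis product, 9.40% other capture product against the 8.80% from the capture odds, and 2.44% target, idle adduct counted. The neighbour flask with 0.570 equiv of second nucleophile has capture odds of 0.0579, a share of 5.47%, and it holds 5.85% other capture product beside 2.54% target, a ratio of 0.434.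

All runs were generated by integration with constants of no real substance; the scatter is artificial.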